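Ring A is a hydroquinone (C1–OH, C4–OH) whose aryloxy group sits on C6 beside C1, with C3 and C5 brominated. The route therefore disconnects the C3–C4 bond and unravels ring A to a squarate-derived cyclobutenone: racemic 3-aryloxy-4-silyloxy-4-vinylcyclobut-2-en-1-one, in which the aryl group is the complete, O-methylated ring B. On heating, the four-membered ring opens to a dienylketene that closes by 6π electrocyclisation and aromatises, so that one operation builds ring A, places the ether oxygen on C6 next to the silylated C1 oxygen and leaves only the C4 hydroxyl free. That free phenol then steers both ring A brominations to C3 and C5 before global deprotection.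

Key step: step 8

Remark on the chemistry: ring A is numbered C1 (OH), C2 (H), C3 (Br), C4 (OH), C5 (Br), C6 (O–ring B), and ring B from its ether carbon. The target is achiral; the only stereocentre on the way (C4 of cyclobutenones 12 and 13) is carried as the racemate and erased in step 8. 2,6-Dibromoanisole and diisopropyl squarate are assumed to be purchased.

Step 1
Reactants: 1 2,6-dibromoanisole
Product: 3 3,5-dibromo-4-methoxyphenol, via aryl pinacol boronate 2 (not isolated)
Conditions: B2pin2, [Ir(OMe)(cod)]2 (cat.), 4,4'-di-tert-butyl-2,2'-bipyridine (cat.), THF, 80 °C; then 30% H2O2, aq NaOH, 0 °C to rt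
Reagents that add atoms: hydrogen peroxide, OO
Why: Sterically governed iridium-catalysed aromatic C–H borylation takes the only C–H without an ortho substituent (para to OMe), aryl bromides being tolerated, and the boronate is oxidised to the phenol in the same flask (C–H borylation/oxidation).

Step 2
Reactants: 3 3,5-dibromo-4-methoxyphenol
Product: 4 2,3,5-tribromo-4-methoxyphenol
Conditions: Br2 (1.0 equiv), CH2Cl2, −20 to 0 °C
Reagents that add atoms: bromine, BrBr
Why: Electrophilic aromatic bromination, in which the free hydroxyl activates only its two equivalent ortho positions and the first bromine deactivates the ring enough for one equivalent of Br2 at low temperature to stop at the monobromide.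

Step 3
Reactants: 5 diisopropyl squarate
Product: 7 3-isopropoxycyclobut-3-ene-1,2-dione, via hydroxycyclobutenone 6 (not isolated)
Conditions: LiAlH(OtBu)3, THF, −78 °C; then 6 M HCl, CH2Cl2, rt
Reagents that add atoms: none
Why: Partial hydride reduction of a squarate ester, in which the bulky aluminium hydride adds once in 1,2 fashion and acid then ionises the carbinol and hydrolyses the resulting oxocarbenium ion with loss of one isopropoxy group to leave the semisquarate ester.

Step 4
Reactants: 7 3-isopropoxycyclobut-3-ene-1,2-dione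
Product: 8 semisquaric acid (3-hydroxycyclobut-3-ene-1,2-dione)
Conditions: 2 M aq HCl, 60 °C; evaporate
Reagents that add atoms: water, O
Why: Acid hydrolysis of a vinylogous ester by addition–elimination at the alkoxy-bearing carbon should give the strongly acidic, water-soluble semisquaric acid, isolated simply by evaporation.

Step 5
Reactants: 8 semisquaric acid; 4 2,3,5-tribromo-4-methoxyphenol
Product: 10 3-(2,3,5-tribromo-4-methoxyphenoxy)cyclobut-3-ene-1,2-dione, via semisquaric chloride 9 (not isolated)
Conditions: (COCl)2 (1.0 equiv), DMF (cat.), CH2Cl2, 0 °C to rt, evaporate; then 4, i-Pr2NEt, CH2Cl2, −40 to 0 °C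
Reagents that add atoms: none
Why: Semisquaric acid is a vinylogous carboxylic acid, so DMF-catalysed chlorination gives its vinylogous acid chloride, which the phenoxide of 4 attacks at the chlorine-bearing carbon by addition–elimination (acylation-type esterification of a phenol) without the chloride being isolated.

Step 6
Reactants: 10 3-(2,3,5-tribromo-4-methoxyphenoxy)cyclobut-3-ene-1,2-dione; 11 vinylmagnesium bromide
Product: 12 rac-4-hydroxy-3-(2,3,5-tribromo-4-methoxyphenoxy)-4-vinylcyclobut-2-en-1-one
Conditions: 11 (1.05 equiv, slow addition), THF, −78 °C; sat. aq NH4Cl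
Reagents that add atoms: none
Why: Grignard 1,2-addition, in which the carbonyl conjugated through the C=C bond to the aryloxy oxygen is a deactivated vinylogous ester, so the vinyl nucleophile should attack the ketone-like carbonyl next to the aryloxy-bearing carbon; the new quaternary carbinol centre forms as the racemate, which needs no control because step 8 erases it.

Step 7
Reactants: 12 rac-4-hydroxy-3-(2,3,5-tribromo-4-methoxyphenoxy)-4-vinylcyclobut-2-en-1-one
Product: 13 rac-4-(tert-butyldimethylsilyloxy)-3-(2,3,5-tribromo-4-methoxyphenoxy)-4-vinylcyclobut-2-en-1-one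
Conditions: TBSOTf, 2,6-lutidine, CH2Cl2, −78 to 0 °C
Reagents that add atoms: tert-butyldimethylsilyl triflate, CC(C)(C)[Si](C)(C)OS(=O)(=O)C(F)(F)F
Why: Silyl triflate silylation of a hindered tertiary alcohol with a weak, non-nucleophilic pyridine base avoids the alkoxide conditions that could open the strained hydroxy ketone.

Step 8
Reactants: 13 rac-4-(tert-butyldimethylsilyloxy)-3-(2,3,5-tribromo-4-methoxyphenoxy)-4-vinylcyclobut-2-en-1-one
Product: 16 4-(tert-butyldimethylsilyloxy)-3-(2,3,5-tribromo-4-methoxyphenoxy)phenol, via dienylketene 14 (not isolated), via cyclohexadienone 15 (not isolated)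
Conditions: PhMe (0.01 M, degassed), 110 °C
Reagents that add atoms: none
Why: Heating should effect conrotatory 4π electrocyclic opening of the C1–C4 bond of the cyclobutenone to the (Z)-dienylketene 14, whose disrotatory 6π electrocyclisation joins the ketene carbon (future C4) to the vinyl terminus (future C3) and gives cyclohexa-2,4-dienone 15, which enolises to the phenol. The closest known reaction type is the Moore rearrangement of squarate-derived 4-alkenyl-4-hydroxy, 4-alkoxy or 4-silyloxy cyclobutenones to hydroquinones and their monoethers. Ring A, a six-membered carbocycle, is closed by this thermally allowed 6π electrocyclisation through the single new C3–C4 bond. No stereocentre is created, and the racemic quaternary centre of 13 becomes the planar C1 of the arene. The selectivity needed is torquoselectivity in the ring opening: the donor silyloxy group rotates outward, which turns the vinyl group inward and cis to the ketene, as cyclisation requires. Regiochemistry is already fixed by the connectivity of 13, which places the aryloxy carbon between the silyloxy carbon (C1) and the former ring CH (C5), and high dilution should keep the phenolic product from trapping the ketene.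

Step 9
Reactants: 16 4-(tert-butyldimethylsilyloxy)-3-(2,3,5-tribromo-4-methoxyphenoxy)phenol
Product: 17 2,6-dibromo-4-(tert-butyldimethylsilyloxy)-3-(2,3,5-tribromo-4-methoxyphenoxy)phenol
Conditions: NBS (2.1 equiv), MeCN, 0 °C to rt
Reagents that add atoms: N-bromosuccinimide, O=C1CCC(=O)N1Br
Why: Electrophilic aromatic bromination directed by the one free hydroxyl, since C3 (ortho to C4–OH, para to the C6 ether oxygen) and C5 (ortho to both) are the most activated positions, the silylated C1 oxygen activates C2 far less, ring B is deactivated, and NBS releases no HBr that could strip the silyl ether.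

Step 10
Reactants: 17 2,6-dibromo-4-(tert-butyldimethylsilyloxy)-3-(2,3,5-tribromo-4-methoxyphenoxy)phenol
Product: 18 3,5-dibromo-2-(2,3,5-tribromo-4-hydroxyphenoxy)benzene-1,4-diol (CNP0084224.0)
Conditions: BBr3 (6 equiv), CH2Cl2, −78 °C to rt; then H2O, 0 °C (aq Na2S2O4 wash, inert atmosphere)
Reagents that add atoms: none
Why: Lewis acid ether cleavage, in which BBr3 demethylates the hindered aryl methyl ether by bromide attack on the O-methyl group and also cleaves the aryl silyl ether, while the diaryl ether and C–Br bonds are inert, so hydrolysis of the aryl borates should release the triol.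

Compound list
1 | 2,6-dibromoanisole (1,3-dibromo-2-methoxybenzene) | COc1c(Br)cccc1Br | starting material
2 | 2-(3,5-dibromo-4-methoxyphenyl)-4,4,5,5-tetramethyl-1,3,2-dioxaborolane | COc1c(Br)cc(cc1Br)B1OC(C)(C)C(C)(C)O1 | intermediate
3 | 3,5-dibromo-4-methoxyphenol | COc1c(Br)cc(O)cc1Br | intermediate
4 | 2,3,5-tribromo-4-methoxyphenol | COc1c(Br)cc(O)c(Br)c1Br | intermediate
5 | diisopropyl squarate (3,4-diisopropoxycyclobut-3-ene-1,2-dione) | CC(C)OC1=C(OC(C)C)C(=O)C1=O | starting material
6 | rac-4-hydroxy-2,3-diisopropoxycyclobut-2-en-1-one | CC(C)OC1=C(OC(C)C)C(=O)C1O | intermediate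
7 | 3-isopropoxycyclobut-3-ene-1,2-dione | CC(C)OC1=CC(=O)C1=O | intermediate
8 | semisquaric acid (3-hydroxycyclobut-3-ene-1,2-dione) | OC1=CC(=O)C1=O | intermediate
9 | semisquaric chloride (3-chlorocyclobut-3-ene-1,2-dione) | ClC1=CC(=O)C1=O | intermediate
10 | 3-(2,3,5-tribromo-4-methoxyphenoxy)cyclobut-3-ene-1,2-dione | COc1c(Br)cc(OC2=CC(=O)C2=O)c(Br)c1Br | intermediate
11 | vinylmagnesium bromide | C=C[Mg]Br | starting material
12 | rac-4-hydroxy-3-(2,3,5-tribromo-4-methoxyphenoxy)-4-vinylcyclobut-2-en-1-one | C=CC1(O)C(=O)C=C1Oc1cc(Br)c(OC)c(Br)c1Br | intermediate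
13 | rac-4-(tert-butyldimethylsilyloxy)-3-(2,3,5-tribromo-4-methoxyphenoxy)-4-vinylcyclobut-2-en-1-one | C=CC1(O[Si](C)(C)C(C)(C)C)C(=O)C=C1Oc1cc(Br)c(OC)c(Br)c1Br | intermediate
14 | (3Z)-4-(tert-butyldimethylsilyloxy)-3-(2,3,5-tribromo-4-methoxyphenoxy)hexa-1,3,5-trien-1-one (dienylketene) | O=C=C/C(Oc1cc(Br)c(OC)c(Br)c1Br)=C(\C=C)O[Si](C)(C)C(C)(C)C | intermediate
15 | 4-(tert-butyldimethylsilyloxy)-3-(2,3,5-tribromo-4-methoxyphenoxy)cyclohexa-2,4-dien-1-one | O=C1CC=C(O[Si](C)(C)C(C)(C)C)C(Oc2cc(Br)c(OC)c(Br)c2Br)=C1 | intermediate
16 | 4-(tert-butyldimethylsilyloxy)-3-(2,3,5-tribromo-4-methoxyphenoxy)phenol | Oc1ccc(O[Si](C)(C)C(C)(C)C)c(Oc2cc(Br)c(OC)c(Br)c2Br)c1 | intermediate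
17 | 2,6-dibromo-4-(tert-butyldimethylsilyloxy)-3-(2,3,5-tribromo-4-methoxyphenoxy)phenol | Oc1c(Br)cc(O[Si](C)(C)C(C)(C)C)c(Oc2cc(Br)c(OC)c(Br)c2Br)c1Br | intermediate
18 | 3,5-dibromo-2-(2,3,5-tribromo-4-hydroxyphenoxy)benzene-1,4-diol | Oc1cc(Br)c(O)c(Br)c1Oc1cc(Br)c(O)c(Br)c1Br | target

Total step count: 10. Longest linear sequence: 8 steps (steps 3–10 from diisopropyl squarate; the ring B branch, steps 1, 2 and 5–10, is equally long).

Steps most likely to fail

1. Step 6. The Grignard reagent may attack the aryloxy-bearing carbon and expel the electron-poor aryloxide (addition–elimination), or add to the vinylogous ester carbonyl, because an aryloxy group deactivates that carbonyl less than an alkoxy group does. The fallback sets out from 7 and comes back at 13: the vinyl carbinol is installed on the alkyl semisquarate, where this carbonyl selectivity is established, and ring B is brought in afterwards. Vinylmagnesium bromide 11 is added to 7 in THF at −78 °C to give rac-4-hydroxy-3-isopropoxy-4-vinylcyclobut-2-en-1-one F1. TBSOTf and 2,6-lutidine convert it into rac-4-(tert-butyldimethylsilyloxy)-3-isopropoxy-4-vinylcyclobut-2-en-1-one F2. LiOH in aqueous THF at 0 °C hydrolyses the vinylogous ester to rac-4-(tert-butyldimethylsilyloxy)-3-hydroxy-4-vinylcyclobut-2-en-1-one F3. (COCl)2 with catalytic DMF turns this vinylogous acid into rac-3-chloro-4-(tert-butyldimethylsilyloxy)-4-vinylcyclobut-2-en-1-one F4. Addition–elimination of phenol 4 with i-Pr2NEt on this β-chloro enone gives 13.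

2. Step 5. The moisture-sensitive vinylogous acid chloride may hydrolyse or self-condense before it meets the hindered, weakly nucleophilic phenoxide, and any leftover oxalyl chloride would acylate the phenol. The fallback sets out from 4 and comes back at 10. Phenol 4 is acylated with one equivalent of purchased squaric acid dichloride (i-Pr2NEt, CH2Cl2, −40 °C) to give 3-chloro-4-(2,3,5-tribromo-4-methoxyphenoxy)cyclobut-3-ene-1,2-dione F1-analogue in function, here labelled F5. The remaining vinylogous acyl chloride is then removed by reduction with Bu3SnH and catalytic Pd(PPh3)4 in toluene at rt (the acid chloride hydrodechlorination type), which gives 10.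

3. Step 8. The dienylketene may be captured intermolecularly by the phenolic product or by traces of water, or the silyl group may be lost at the reaction temperature, followed by oxidation to the quinone. The fallback sets out from 4 and comes back at 16 by a conventional diaryl ether route. Nucleophilic aromatic substitution of 4 on purchased 4-(benzyloxy)-2-fluorobenzaldehyde (K2CO3, DMF, 100 °C) gives 4-(benzyloxy)-2-(2,3,5-tribromo-4-methoxyphenoxy)benzaldehyde F6. Baeyer–Villiger oxidation with mCPBA in CH2Cl2 gives 4-(benzyloxy)-2-(2,3,5-tribromo-4-methoxyphenoxy)phenyl formate F7, which K2CO3 in MeOH cleaves to 4-(benzyloxy)-2-(2,3,5-tribromo-4-methoxyphenoxy)phenol F8. TBSCl and imidazole in DMF give tert-butyl[4-(benzyloxy)-2-(2,3,5-tribromo-4-methoxyphenoxy)phenoxy]dimethylsilane F9. Debenzylation with BCl3 and pentamethylbenzene in CH2Cl2 at −78 °C (hydrogenolysis is avoided because of the aryl bromides) gives 16.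

Further compounds
F1 | step 6 | rac-4-hydroxy-3-isopropoxy-4-vinylcyclobut-2-en-1-one | C=CC1(O)C(=O)C=C1OC(C)C
F2 | step 6 | rac-4-(tert-butyldimethylsilyloxy)-3-isopropoxy-4-vinylcyclobut-2-en-1-one | C=CC1(O[Si](C)(C)C(C)(C)C)C(=O)C=C1OC(C)C
F3 | step 6 | rac-4-(tert-butyldimethylsilyloxy)-3-hydroxy-4-vinylcyclobut-2-en-1-one | C=CC1(O[Si](C)(C)C(C)(C)C)C(=O)C=C1O
F4 | step 6 | rac-3-chloro-4-(tert-butyldimethylsilyloxy)-4-vinylcyclobut-2-en-1-one | C=CC1(O[Si](C)(C)C(C)(C)C)C(=O)C=C1Cl
F5 | step 5 | 3-chloro-4-(2,3,5-tribromo-4-methoxyphenoxy)cyclobut-3-ene-1,2-dione | COc1c(Br)cc(OC2=C(Cl)C(=O)C2=O)c(Br)c1Br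
F6 | step 8 | 4-(benzyloxy)-2-(2,3,5-tribromo-4-methoxyphenoxy)benzaldehyde | COc1c(Br)cc(Oc2cc(OCc3ccccc3)ccc2C=O)c(Br)c1Br
F7 | step 8 | 4-(benzyloxy)-2-(2,3,5-tribromo-4-methoxyphenoxy)phenyl formate | COc1c(Br)cc(Oc2cc(OCc3ccccc3)ccc2OC=O)c(Br)c1Br
F8 | step 8 | 4-(benzyloxy)-2-(2,3,5-tribromo-4-methoxyphenoxy)phenol | COc1c(Br)cc(Oc2cc(OCc3ccccc3)ccc2O)c(Br)c1Br
F9 | step 8 | tert-butyl[4-(benzyloxy)-2-(2,3,5-tribromo-4-methoxyphenoxy)phenoxy]dimethylsilane | COc1c(Br)cc(Oc2cc(OCc3ccccc3)ccc2O[Si](C)(C)C(C)(C)C)c(Br)c1Br
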